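The middle flavan unit is not taken from catechin: its ring C (O1, C2, C3, C4, C4a, C8a) is disconnected at O1–C2 and C4–C4a into a phenol and a three-carbon epoxy aldehyde. The precursor is a benzylated, bromine-capped catechin already bonded through C4 to a 3,5-bis(benzyloxy)phenol. One operation, titanium-templated ortho-hydroxyalkylation followed by 6-endo epoxide opening, annulates ring C as a flavan-3,4-diol. It exploits the ortho pair C4a/O1 of ring A, the catechol ring B that activates C2, and the 2,3-trans relation encoded in the trans-epoxide; the C4 hydroxyl it installs is the leaving group for the later 4→6 bond.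

Key step: step 7

Assumption: C4 of ether 4 and of diol 11 is ionised in the following step, so its configuration is immaterial and 11 is listed without a C4 descriptor; 3,5-bis(benzyloxy)phenol is taken as a commercial compound.

The target is read as catechin-(4α→8)-catechin-(4α→6)-catechin: three (2R,3S) units, both interflavan bonds 3,4-trans.

Step 1
Reactants: 1 (+)-catechin
Product: 2 5,7,3',4'-tetra-O-benzyl-(+)-catechin
Conditions: BnBr, K2CO3, DMF, 0 °C to rt
Reagents that add atoms: benzyl bromide, BrCc1ccccc1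
Why: Williamson ether synthesis, in which K2CO3 deprotonates only the four phenols, so the less acidic secondary 3-OH should stay free and no stereocentre is touched.

Step 2
Reactants: 2 5,7,3',4'-tetra-O-benzyl-(+)-catechin
Product: 3 8-bromo-5,7,3',4'-tetra-O-benzyl-(+)-catechin
Conditions: NBS, CH2Cl2, −78 °C to rt
Reagents that add atoms: N-bromosuccinimide, O=C1CCC(=O)N1Br
Why: Electrophilic aromatic bromination, in which C8 is the most reactive carbon of the 5,7-dialkoxy ring A, so one equivalent of NBS should give the 8-bromide that later serves as a removable cap.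

Step 3
Reactants: 3 8-bromo-5,7,3',4'-tetra-O-benzyl-(+)-catechin
Product: 4 (2R,3S,4S)-8-bromo-4-(2-ethoxyethoxy)-5,7,3',4'-tetra-O-benzylflavan-3-ol (4β ether)
Conditions: DDQ, 2-ethoxyethanol, CH2Cl2, rt
Reagents that add atoms: 2-ethoxyethanol, CCOCCO
Why: DDQ benzylic oxidation, in which hydride abstraction at C4 gives a cation stabilised by the ring A oxygens that the alcohol traps, the expected 4β ether being a stable, ionisable C4 donor.

Step 4
Reactants: 4 (2R,3S,4S)-8-bromo-4-(2-ethoxyethoxy)-5,7,3',4'-tetra-O-benzylflavan-3-ol, 5 3,5-bis(benzyloxy)phenol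
Product: 6 (2R,3S,4R)-8-bromo-5,7-bis(benzyloxy)-2-[3,4-bis(benzyloxy)phenyl]-4-[2,4-bis(benzyloxy)-6-hydroxyphenyl]chroman-3-ol (2,3-trans, 3,4-trans, 4α-aryl)
Conditions: TMSOTf (cat.), 5 (3 equiv), CH2Cl2, −78 to −30 °C
Reagents that add atoms: none
Why: Lewis acid-promoted Friedel–Crafts coupling of the interflavan type, in which the C4 cation should be attacked by the less hindered ortho carbon of the phenol from the face anti to the 3-OH of the 2,3-trans unit (3,4-trans, 4α), while the C8 bromine stops self-condensation.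

Step 5
Reactants: 7 3,4-bis(benzyloxy)benzaldehyde
Product: 8 (E)-3-[3,4-bis(benzyloxy)phenyl]prop-2-enal
Conditions: Ph3P=CHCHO, toluene, 80 °C
Reagents that add atoms: (triphenylphosphoranylidene)acetaldehyde, O=CC=P(c1ccccc1)(c1ccccc1)c1ccccc1
Why: Wittig olefination with a stabilised ylide, which should give the (E)-enal selectively.

Step 6
Reactants: 8 (E)-3-[3,4-bis(benzyloxy)phenyl]prop-2-enal
Product: 9 (2R,3S)-3-[3,4-bis(benzyloxy)phenyl]oxirane-2-carbaldehyde (trans-epoxide)
Conditions: aq. H2O2, (R)-2-[bis(3,5-bis(trifluoromethyl)phenyl)(trimethylsilyloxy)methyl]pyrrolidine (10 mol%), CH2Cl2, rt; used crude at once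
Reagents that add atoms: hydrogen peroxide, OO
Why: Organocatalytic epoxidation of an enal through iminium and enamine intermediates (Jørgensen–Hayashi catalyst), in which the catalyst shields one face of the iminium ion so that peroxide adds to the β-carbon and closes to the trans-(2R,3S)-epoxide under catalyst control.

Step 7
Reactants: 6 (2R,3S,4R)-8-bromo-5,7-bis(benzyloxy)-2-[3,4-bis(benzyloxy)phenyl]-4-[2,4-bis(benzyloxy)-6-hydroxyphenyl]chroman-3-ol, 9 (2R,3S)-3-[3,4-bis(benzyloxy)phenyl]oxirane-2-carbaldehyde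
Product: 11 8-bromo-5,7,3',4'-tetra-O-benzylcatechin-(4α→8)-[(2R,3S)-5,7,3',4'-tetra-O-benzyl-2,3-trans-flavan-3,4-diol] (both C4 carbinol epimers), via epoxy carbinol adduct 10 (not isolated)
Conditions: Ti(OiPr)4 (2.2 equiv), toluene, rt; then 9, CH2Cl2, 0 °C to rt, then 40 °C; aq. potassium sodium tartrate work-up
Reagents that add atoms: none
Why: Ti(OiPr)4 turns the phenol of 6 into an aryloxytitanium species that binds the aldehyde of 9 and delivers it in a six-membered transition state to the only free ortho carbon (the future C4a), giving the titanium-chelated epoxy alkoxide 10, whose aryl oxygen then opens the epoxide at the distal benzylic carbon. The closest known reactions are the ortho-specific hydroxyalkylation of magnesium and titanium phenoxides with α-oxygenated aldehydes, the Ti(OiPr)4-assisted C3-selective opening of 2,3-epoxy alcohols, and the 6-endo epoxide closure used in de novo flavan-3-ol syntheses. Ring C closes in the 6-endo-tet mode by attack of O1 on C2, after the intermolecular C4a–C4 bond. C3 is carried unchanged from 9, C2 is set by inversion at the epoxide carbon so that the trans-epoxide maps onto the 2,3-trans (2R,3S) unit (a looser, cation-like transition state would converge on the same diequatorial isomer), and C4 forms without control and is erased in step 8. The step needs ortho rather than para C-attack, secured by metal-phenoxide delivery and by the para carbon lying between two benzyloxy groups, and 6-endo rather than 5-exo closure, secured by the electron-rich ring B at C2 and by titanium chelation of the C4 alkoxide and the epoxide oxygen.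

Step 8
Reactants: 11 8-bromo-5,7,3',4'-tetra-O-benzylcatechin-(4α→8)-[(2R,3S)-5,7,3',4'-tetra-O-benzyl-2,3-trans-flavan-3,4-diol], 3 8-bromo-5,7,3',4'-tetra-O-benzyl-(+)-catechin
Product: 12 dodeca-O-benzyl-8-bromocatechin-(4α→8)-catechin-(4α→6)-(8-bromocatechin)
Conditions: BF3·OEt2 (0.2 equiv), 3 (4 equiv), 4 Å MS, CH2Cl2, −40 to −10 °C
Reagents that add atoms: none
Why: Biomimetic interflavan coupling of the Friedel–Crafts type, in which either C4 epimer of the diol ionises to the same benzylic cation, which should be captured anti to the 3-OH (3,4-trans, 4α) by C6 of 3, the only free ring A carbon of the bromine-capped nucleophile.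

Step 9
Reactants: 12 dodeca-O-benzyl-8-bromocatechin-(4α→8)-catechin-(4α→6)-(8-bromocatechin)
Product: 13 catechin-(4α→8)-catechin-(4α→6)-catechin (CNP0178679.4)
Conditions: H2 (1 atm), Pd(OH)2/C, Et3N, THF/MeOH/H2O, rt
Reagents that add atoms: none
Why: Catalytic hydrogenolysis should cleave the twelve benzyl ethers and both aryl–bromine bonds in one operation, Et3N trapping HBr so that the acid-labile interflavan bonds and all eight stereocentres stay intact.

Compound list

1 | (+)-catechin, (2R,3S)-2-(3,4-dihydroxyphenyl)chromane-3,5,7-triol | O[C@H]1Cc2c(O)cc(O)cc2O[C@@H]1c1ccc(O)c(O)c1 | starting material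

2 | 5,7,3',4'-tetra-O-benzyl-(+)-catechin, (2R,3S) | O[C@H]1Cc2c(OCc3ccccc3)cc(OCc3ccccc3)cc2O[C@@H]1c1ccc(OCc2ccccc2)c(OCc2ccccc2)c1 | intermediate

3 | 8-bromo-5,7,3',4'-tetra-O-benzyl-(+)-catechin, (2R,3S) | O[C@H]1Cc2c(OCc3ccccc3)cc(OCc3ccccc3)c(Br)c2O[C@@H]1c1ccc(OCc2ccccc2)c(OCc2ccccc2)c1 | intermediate

4 | (2R,3S,4S)-8-bromo-4-(2-ethoxyethoxy)-5,7,3',4'-tetra-O-benzylflavan-3-ol (4β ether) | O[C@H]1[C@@H](OCCOCC)c2c(OCc3ccccc3)cc(OCc3ccccc3)c(Br)c2O[C@@H]1c1ccc(OCc2ccccc2)c(OCc2ccccc2)c1 | intermediate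

5 | 3,5-bis(benzyloxy)phenol | Oc1cc(OCc2ccccc2)cc(OCc2ccccc2)c1 | starting material

6 | (2R,3S,4R)-8-bromo-5,7-bis(benzyloxy)-2-[3,4-bis(benzyloxy)phenyl]-4-[2,4-bis(benzyloxy)-6-hydroxyphenyl]chroman-3-ol (2,3-trans, 3,4-trans) | O[C@H]1[C@H](c2c(O)cc(OCc3ccccc3)cc2OCc2ccccc2)c2c(OCc3ccccc3)cc(OCc3ccccc3)c(Br)c2O[C@@H]1c1ccc(OCc2ccccc2)c(OCc2ccccc2)c1 | intermediate

7 | 3,4-bis(benzyloxy)benzaldehyde | O=Cc1ccc(OCc2ccccc2)c(OCc2ccccc2)c1 | starting material

8 | (E)-3-[3,4-bis(benzyloxy)phenyl]prop-2-enal | O=C/C=C/c1ccc(OCc2ccccc2)c(OCc2ccccc2)c1 | intermediate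

9 | (2R,3S)-3-[3,4-bis(benzyloxy)phenyl]oxirane-2-carbaldehyde (trans) | O=C[C@@H]1O[C@H]1c1ccc(OCc2ccccc2)c(OCc2ccccc2)c1 | intermediate

10 | epoxy carbinol adduct: 6 carrying, at the free carbon ortho to its phenolic OH, a CH(OH) group bonded to C2 of the intact trans-3-[3,4-bis(benzyloxy)phenyl]oxirane (carbinol epimers) | O[C@H]1[C@H](c2c(O)c(C(O)[C@@H]3O[C@H]3c3ccc(OCc4ccccc4)c(OCc4ccccc4)c3)c(OCc3ccccc3)cc2OCc2ccccc2)c2c(OCc3ccccc3)cc(OCc3ccccc3)c(Br)c2O[C@@H]1c1ccc(OCc2ccccc2)c(OCc2ccccc2)c1 | intermediate (not isolated)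

11 | 8-bromo-5,7,3',4'-tetra-O-benzylcatechin-(4α→8)-[(2R,3S)-5,7,3',4'-tetra-O-benzyl-2,3-trans-flavan-3,4-diol], C4 carbinol epimers | O[C@H]1[C@H](c2c(OCc3ccccc3)cc(OCc3ccccc3)c3c2O[C@H](c2ccc(OCc4ccccc4)c(OCc4ccccc4)c2)[C@@H](O)C3O)c2c(OCc3ccccc3)cc(OCc3ccccc3)c(Br)c2O[C@@H]1c1ccc(OCc2ccccc2)c(OCc2ccccc2)c1 | intermediate

12 | dodeca-O-benzyl-8-bromocatechin-(4α→8)-catechin-(4α→6)-(8-bromocatechin) | O[C@H]1[C@H](c2c(OCc3ccccc3)cc(OCc3ccccc3)c3c2O[C@H](c2ccc(OCc4ccccc4)c(OCc4ccccc4)c2)[C@@H](O)[C@@H]3c2c(OCc3ccccc3)c(Br)c3c(c2OCc2ccccc2)C[C@H](O)[C@@H](c2ccc(OCc4ccccc4)c(OCc4ccccc4)c2)O3)c2c(OCc3ccccc3)cc(OCc3ccccc3)c(Br)c2O[C@@H]1c1ccc(OCc2ccccc2)c(OCc2ccccc2)c1 | intermediate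

13 | catechin-(4α→8)-catechin-(4α→6)-catechin (CNP0178679.4) | Oc1cc(O)c2c(c1)O[C@H](c1ccc(O)c(O)c1)[C@@H](O)[C@@H]2c1c(O)cc(O)c2c1O[C@H](c1ccc(O)c(O)c1)[C@@H](O)[C@@H]2c1c(O)cc2c(c1O)C[C@H](O)[C@@H](c1ccc(O)c(O)c1)O2 | target

Total step count: 9. Longest linear sequence: 7 steps (steps 1, 2, 3, 4, 7, 8, 9).

Steps most likely to fail

Step 7. The benzylic C4 alkoxide of the adduct, on a phloroglucinol-type ring with a free ortho oxygen, may ionise to an ortho-quinone methide and oligomerise before ring C closes. The phenoxide may also close in the 5-exo mode, or the Lewis acid may rearrange the electron-rich epoxy aldehyde before it is captured. The fallback sets out from 6 and enal 8 and comes back at 11; ring C is closed by an oxa-6π electrocyclisation instead of an epoxide opening. Phenol 6 and enal 8 are condensed (PhB(OH)2, AcOH cat., toluene, 80 °C) through the ortho-quinone methide to the flav-3-ene F1, obtained as both C2 epimers. Dihydroxylation with OsO4 (cat.) and NMO in acetone/H2O, which on flav-3-enes takes place anti to the 2-aryl group, should give the 2,3-trans-3,4-cis diols. Chromatographic separation of the two diastereomers should deliver the (2R,3S) one, which is 11 as its 4β-hydroxy epimer. This variant has no control at C2, so about half of the material would be lost.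

Step 4. The C4 cation may attack the para carbon of 5 (between the two benzyloxy groups) or its oxygen, or alkylate both ortho carbons, so that the regiochemistry on which the 4→8 connectivity rests is eroded. The fallback sets out from 4 and comes back at 6. Ether 4 is coupled (TMSOTf cat., THF/CH2Cl2, −40 °C) with excess phloroglucinol (benzene-1,3,5-triol, Oc1cc(O)cc(O)c1), whose three ring carbons are equivalent, to give the triol F2, the protected analogue of the classical catechin-(4α→2)-phloroglucinol adduct. Two-fold O-benzylation (BnBr 2 equiv, K2CO3, DMF, 0 °C) should then take place at the unhindered para hydroxyl and at one of the two equivalent ortho hydroxyls, the last hydroxyl, flanked by the C4 substituent, being the slowest, to give 6.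

Step 8. The middle-unit C4 cation may be captured by the free C6 positions of a second molecule of 11 faster than by the hindered, bromine-deactivated C6 of 3, and the Lewis acid may cleave the upper interflavan bond.

Further compounds

F1 | step 7 | 8-bromo-5,7,3',4'-tetra-O-benzylcatechin-(4α→8)-[5,7,3',4'-tetra-O-benzylflav-3-ene], both C2 epimers | O[C@H]1[C@H](c2c(OCc3ccccc3)cc(OCc3ccccc3)c3c2OC(c2ccc(OCc4ccccc4)c(OCc4ccccc4)c2)C=C3)c2c(OCc3ccccc3)cc(OCc3ccccc3)c(Br)c2O[C@@H]1c1ccc(OCc2ccccc2)c(OCc2ccccc2)c1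
F2 | step 4 | (2R,3S,4R)-8-bromo-5,7-bis(benzyloxy)-2-[3,4-bis(benzyloxy)phenyl]-4-(2,4,6-trihydroxyphenyl)chroman-3-ol | O[C@H]1[C@H](c2c(O)cc(O)cc2O)c2c(OCc3ccccc3)cc(OCc3ccccc3)c(Br)c2O[C@@H]1c1ccc(OCc2ccccc2)c(OCc2ccccc2)c1
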